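The data are simulated for an exercise, and the scatter is random.

The reagent is the partner to watch, since it is the limiting reagent in Saturday's flask (0.160 M against 0.200 M) and in Monday's. Monday's 0.0600 M of reagent can therefore take starting material down to 40.0% of its charge and no lower. In Thursday's flask the starting material is the limiting one, with 0.100 M against 0.160 M of reagent.

| flask | starting material | reagent | free catalyst | time |
|---|---|---|---|---|
| Saturday's | 0.200 M | 0.160 M | 0.0100 M |  |
| Thursday's | 0.100 M | 0.160 M | 0.0100 M |  |
| Sunday's | 0.200 M | 0.160 M | 0.0150 M |  |
| Monday's | 0.100 M | 0.0600 M | 0.0100 M | 26 min |

| Saturday's run: time / min | Saturday's run: [starting material] / M | Thursday's run: time / min | Thursday's run: [starting material] / M | Sunday's run: time / min | Sunday's run: [starting material] / M |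
|---|---|---|---|---|---|
| 1.0 | 0.1990 | 1.0 | 0.0978 | 1.0 | 0.2012 |
| 2.3 | 0.1974 | 2.3 | 0.0943 | 2.3 | 0.1925 |
| 5.2 | 0.1845 | 5.2 | 0.0912 | 5.2 | 0.1749 |
| 12 | 0.1378 | 12 | 0.0637 | 12 | 0.1184 |
| 26 | 0.0686 | 26 | 0.0170 | 26 | 0.0485 |

(each reading ± 0.002 M)

- reaction order in [free catalyst] at the outset, round the charge of the Saturday's run, defined at two percent of the starting material turned into target
- reaction order in [starting material] at the outset, round the charge of the Saturday's run, defined at two percent of the starting material turned into target (one fixed amount of target, the same in the runs compared)
- starting material in the Monday's run at 26 min, as a share of the starting material charged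

- Overall: starting material + reagent -> target, with free catalyst as catalyst.
- Constant volume, constant temperature.
- The analysis sees a species whether free or bound.
- An order is taken over about fifteen percent of the charge, up and down.

Saturday's flask loses starting material at 0.00113 M/min over its first 2.3 min, but at 0.00687 M/min between 5.2 min and 12 min. That is faster, although both partners have fallen by then. So these readings do not fit a constant k in dS/dt = −kSR, with S and R the present concentrations.

But k may grow with time, and one quantity survives that. With S° and R° the charges, S − R stays equal to S° − R°, so ln[(S/R)(R°/S°)] = (S° − R°)τ, where τ is the integral of k over time. Using R = R° − S° + S, Saturday's reading at 26 min gives τ = 16.3 /M, and Thursday's gives 17.3 /M. We carry their mean, 16.8 /M, as the reaction clock at that time, and we assume that it also holds for Monday's flask, which is charged with the same 0.0100 M of free catalyst.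

Set on Monday's charge, our clock leaves 57.7% of the starting material at 26 min.

The forecast is a little higher, at 59% (53% to 68%), with 0.65 (0.4 to 1.2) for the catalyst order and 0.5 (0.25 to 0.95) for the starting-material order. It adds: “Slower activation at low reagent would push this higher”.

The flask gives 0.56 for the catalyst order, 0.28 for the starting-material order and 51.8% for Monday's starting material, the last below the forecast's range.

    active catalyst + starting material → catalyst-substrate complex (10.08 /M/min)
    catalyst-substrate complex + reagent → loaded catalyst (46.14 /M/min)
    loaded catalyst → target + active catalyst (2.304 /min)
    free catalyst + reagent → active catalyst + reagent (1.194 /M/min)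

The apparent order in reagent early in Saturday's run is 0.51. Read back from Monday's result, the clock at 26 min stands at 24.2 /M, ahead of the 16.8 /M we carried. Saturday's and Sunday's flasks share their starting material and reagent charges, so the same reckoning puts both at τ = 7.19 /M when target reaches half of the starting material charged. Saturday's flask gets there at 19.5 min and Sunday's at 14.8 min, a mean clock pace of 0.369 /M/min against 0.486 /M/min.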